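A small charge of initiator, 0.25 mM in the delta run beside 20 mM of solid substrate, invites a balance first: by 10.0 min that run had lost 2.68 mM of solid, 10.7 times the initiator charged, so we read the initiator as starting something that repeats, a chain.

- delta: solid substrate 20 mM; gas 4.5 mM (held); initiator 0.25 mM; run made earlier
- flask: solid substrate 20 mM; gas 4.5 mM (held); initiator 0.50 mM; time 30 min

delta run (percent of the solid substrate charged)

| time / min | target / % | solid substrate / % | isomer of the product / % |
|---|---|---|---|
| 2.50 | 2.2 | 96.3 | 0.5 |
| 5.00 | 5.7 | 92.8 | 0.4 |
| 6.00 | 6.6 | 91.8 | 1.8 |
| 10.0 | 10.0 | 86.6 | 3.6 |

(scatter of a reading: 0.3 percentage points)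

- concentration of target at 30 min, in mM
- concentration of solid substrate at 30 min, in mM
- concentration of isomer of the product at 30 min, in mM
- concentration of reagent at 30 min, in mM

- given per volume of solution although it is solid: solid substrate
- the earlier runs were read with a standard deviation of 0.3 percentage points
- at the start none of the solid substrate is in solution
- at the start none of the gas is in solution
- no earlier run changes the charge of initiator; that part of a forecast is a guess

The delta run's solid falls nearly straight, at 0.288 mM min⁻¹ up to 5.00 min, and up to its last reading at 0.268 mM min⁻¹, which we call the feed: the solid lost per minute, a zero-order rate as read from that run. A bench rule for a chain, with all else held, takes the rate in proportion to the initiator, so by that rule twice the charge gives 3.92 mM of solid in the asked flask. That rule needs dissolved substrate waiting for a faster chain, and here is its border: in the delta run, target plus isomer of the product over solid lost reads 1.01 at its last reading, with a scatter of 0.3 percentage points on each reading, so these readings show no store of dissolved substrate beyond that scatter. We therefore take dissolving as the rate-limiting step and, guessing since no run tests it, keep the feed unchanged: 12.0 mM of solid, and 8.04 mM of target and isomer of the product together.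

The forecast, saying “Doubling the initiator is a guess”, gives target 6 mM, solid 7 mM (up to 11 mM), isomer of the product 6.8 mM and reagent 3.2 mM, so its solid stands lower than ours.

The asked flask gives target 4.36 mM, solid 11.6 mM, isomer of the product 4.01 mM and reagent 3.28 mM.

    starting material + second chain carrier → released group + first chain carrier (k = 36000 L mol⁻¹ s⁻¹)
    initiator → 2 initiating radical (k = 0.00220 min⁻¹)
    solid substrate ⇌ starting material, rate k3*(cs3 - [starting material]) while solid is left; crystals form when [starting material] > cs3 (solubility = 7.00 mM, k = 0.0400 min⁻¹)
    reagent + first chain carrier → target + second chain carrier (k = 1.30 × 10⁵ L mol⁻¹ s⁻¹)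
    starting material + initiating radical → capped initiator + first chain carrier (k = 2.00 × 10⁵ L mol⁻¹ s⁻¹)
    gas ⇌ reagent, rate k6*(csat - [reagent]) (kL = 0.230 min⁻¹)
    2 first chain carrier → ended chains (k = 8.70 × 10⁶ L mol⁻¹ s⁻¹)
    target ⇌ isomer of the product (K = 1.70, k = 0.0870 min⁻¹)

The solid lies near our 12.0 mM and above the forecast's 7 mM, and target plus isomer of the product come to 8.37 mM against our 8.04 mM. With the initiator changed and nothing else, the solid at 10.0 min stays at 17.2 mM, as in the delta run with 17.2 mM. The same flask read at 20 min is, by the feed, expected to hold 14.6 mM of solid, and it holds 14.4 mM.

The earlier runs and the new flask stem from a simulated flask with constants of no real substance.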